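**Strategy.** Epoxytwinol A is a C2-symmetric dimer: two epoxyquinol rings fused to a cycloocta-1,5-diene whose allylic CH positions are spanned by two 2-methyl-3,6-dihydro-2H-pyran bridges. The route keeps one bridge open to the end. Its CH(CH3)–O bond is made last by cobalt-catalysed Markovnikov hydroalkoxylation of a vinyl group on one allylic ring CH by the hydroxyl on the allylic CH across the same tetrasubstituted C=C; the concave shape of the bicycle sets the methyl stereocentre. The precursor, a vinyl triol that already holds the eight-membered ring and the other pyran, comes from one monomer used as 2H-pyran dienophile and as silyloxy-triene diene (Diels–Alder, retro-aldol, vinylogous Mukaiyama aldol).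

Key step: step 14

Remark: in step 3 the enantiomer of diisopropyl tartrate that delivers the (5R,6S)-epoxide 4 is fixed in a first screen.
Remark: pyran 11 exists as two methyl epimers that interconvert through dienal 10; the epimer drawn is the one expected to react in step 10.

**Route**

Step 1
Reactants: 1 2-hydroxy-5-methoxybenzaldehyde
Product: 2 2-(hydroxymethyl)-4-methoxyphenol
Conditions: NaBH4, MeOH, 0 °C
Reagents that add atoms: none
Why: Chemoselective borohydride reduction of the aryl aldehyde; no stereocentre is formed.

Step 2
Reactants: 2 2-(hydroxymethyl)-4-methoxyphenol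
Product: 3 quinone monoketal
Conditions: PhI(OAc)2, MeOH, 0 °C
Reagents that add atoms: methanol, CO
Why: Oxidative dearomatisation of a para-methoxyphenol by iodine(III) in methanol should give the 4,4-dimethoxy dienone, the phenol carbon becoming the carbonyl.

Step 3
Reactants: 3 quinone monoketal
Product: 4 epoxy ketone
Conditions: Ph3COOH, NaHMDS, DIPT of the enantiomeric series that gives the (5R,6S)-epoxide, toluene, −65 → −40 °C
Reagents that add atoms: trityl hydroperoxide, OOC(c1ccccc1)(c1ccccc1)c1ccccc1
Why: Tartrate-mediated nucleophilic (Weitz–Scheffer-type) epoxidation, in which the sodium tartrate/peroxide aggregate held by the free CH2OH attacks the unsubstituted enone C5=C6 from one face and so sets both epoxide carbons.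

Step 4
Reactants: 4 epoxy ketone
Product: 5 epoxy diol ketal
Conditions: DIBAL-H (3 equiv), THF, −78 °C; Rochelle salt
Reagents that add atoms: none
Why: 1,2-Reduction of the enone carbonyl, with aluminium bound to the epoxide oxygen so that hydride enters syn to the epoxide and the new hydroxyl should be trans to it.

Step 5
Reactants: 5 epoxy diol ketal
Product: 6 enone diol
Conditions: montmorillonite K-10 (wet), CH2Cl2, rt
Reagents that add atoms: water, O
Why: Mild acid hydrolysis of the allylic dimethyl ketal unveils the enone, while the electron-poor epoxide and the allylic alcohols should tolerate the clay.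

Step 6
Reactants: 6 enone diol
Product: 7 iodoenone
Conditions: I2, PhI(OCOCF3)2, pyridine, CH2Cl2, 0 °C → rt, dark
Reagents that add atoms: iodine, II
Why: Pyridine-mediated α-iodination of the enone (addition–elimination) at its only vinylic C–H.

Step 7
Reactants: 7 iodoenone; 8 (E)-tributyl(prop-1-en-1-yl)stannane
Product: 9 monomer diol
Conditions: Pd2(dba)3 (cat.), AsPh3, CuI (cat.), NMP, rt
Reagents that add atoms: none
Why: Stille coupling of the α-iodoenone with retention of the (E)-alkene geometry under neutral conditions that spare the epoxy ketone.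

Step 8
Reactants: 9 monomer diol
Product: 11 hydroxy-2H-pyran, via dienal 10 (not isolated)
Conditions: activated MnO2, CH2Cl2, rt; filtered, kept as a dilute solution and used at once
Reagents that add atoms: none
Why: MnO2 should oxidise the unhindered primary allylic alcohol faster than the secondary one, and the resulting dienal closes by thermal oxa-6π electrocyclisation.

Step 9
Reactants: 11 hydroxy-2H-pyran (one part of the solution)
Product: 14 silyloxy triene, via O-silyl pyran 12 (not isolated), via O-silyl dienal 13 (not isolated)
Conditions: TESOTf (2.5 equiv), Et3N (4 equiv), CH2Cl2, −78 °C → rt; used crude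
Reagents that add atoms: triethylsilyl triflate, CC[Si](CC)(CC)OS(=O)(=O)C(F)(F)F
Why: Soft enolisation, in which the silyl triflate caps the hydroxyl, then traps the dienal valence tautomer as its O-silyl oxocarbenium ion, which Et3N deprotonates at the ε-methyl group to give the s-cis-locked bis-exocyclic 1-silyloxy diene carrying a vinyl group (OSi and vinyl both outside).

Step 10
Reactants: 11 hydroxy-2H-pyran; 14 silyloxy triene (1.5 equiv)
Product: 15 Diels–Alder adduct
Conditions: toluene/CH2Cl2, BHT (cat.), rt → 40 °C, dark
Reagents that add atoms: none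
Why: Normal-demand Diels–Alder reaction of the locked 1-silyloxy diene with the enone C=C of the pyran, with ortho regiochemistry (vinyl-bearing terminus to the β-carbon), on the diene face anti to the pseudo-axial allylic OTES and on the dienophile face anti to the pyran methyl (the hydroxyl face), which should fix the two CH–CH stereocentres that survive to the target.

Step 11
Reactants: 15 Diels–Alder adduct
Product: 17 seco keto-aldehyde, via desilylated aldol 16 (not isolated)
Conditions: TBAF (2.5 equiv), AcOH (1.2 equiv), THF, −20 → 0 °C; pH 7 buffer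
Reagents that add atoms: none
Why: Fluoride frees the β-alkoxide beside the quaternary α-carbon and retro-aldol fragmentation, driven by loss of the quaternary centre and by enal and enone conjugation, should open the six-membered ring while the CH–CH bond and its two stereocentres stay untouched.

Step 12
Reactants: 17 seco keto-aldehyde
Product: 19 tris-silyl cyclooctadiene, via silyl dienol ether 18 (not isolated)
Conditions: TESOTf (4 equiv), Et3N (5 equiv), CH2Cl2, −78 → −40 °C
Reagents that add atoms: triethylsilyl triflate, CC[Si](CC)(CC)OS(=O)(=O)C(F)(F)F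
Why: One-pot silylation and intramolecular vinylogous Mukaiyama aldol, in which the silyl dienol ether formed by γ-deprotonation of the enone should attack the silyl-activated aldehyde through its γ-carbon (the α-carbon is fully substituted) to close the eight-membered ring, on the aldehyde face anti to the neighbouring OTES and in the s-trans enal conformation, so that the new C–O is cis to the vinyl-bearing CH while the tether fixes the new O–CH centre of the pyran.

Step 13
Reactants: 19 tris-silyl cyclooctadiene
Product: 20 vinyl triol
Conditions: HF·pyridine, pyridine, THF, 0 °C → rt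
Reagents that add atoms: none
Why: Fluoride cleavage of the three silyl ethers under buffered, mildly acidic conditions that should not trigger vinylogous retro-aldol or epoxide opening.

Step 14
Reactants: 20 vinyl triol
Product: 21 epoxytwinol A
Conditions: Co(II) salen complex [N,N′-bis(3,5-di-tert-butylsalicylidene)-1,2-cyclohexanediamine cobalt] (5 mol%), N-fluoro-2,4,6-trimethylpyridinium tetrafluoroborate (1.5 equiv), (Me2SiH)2O (1.5 equiv), PhCF3, 0 °C → rt
Reagents that add atoms: none
Why: A cobalt(III) hydride, formed from the salen complex, the N-fluoropyridinium oxidant and the silane, transfers a hydrogen atom to the terminal vinyl carbon (Markovnikov), and the secondary radical is captured by cobalt and oxidised to an alkyl–Co(IV) species that the allylic hydroxyl across the tetrasubstituted ring C=C displaces (radical–polar crossover). The closest known reaction type is the Co(salen)-catalysed Mukaiyama-type hydroalkoxylation of unactivated alkenols to tetrahydrofurans and tetrahydropyrans. The ring closes in a 6-exo-trig mode and gives the oxygen-bridged boat pyran across the two allylic CH positions of the cyclooctadiene. The new CH(CH3)–O stereocentre is substrate-controlled, because in the closing conformation the endo side of the reacting carbon lies against the enone C=C of the other monomer unit, so the methyl group should take the exo position found in the target. The step needs chemoselectivity for the monosubstituted alkene over the two tetrasubstituted enones and the epoxy ketones, which the steric demand of the cobalt hydride should secure. It also needs site selectivity among three hydroxyls, which geometry secures, since only the CH–OH that is cis to the vinyl-bearing CH across the ring double bond can reach the reacting carbon.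

**Compound list**

1 | 2-hydroxy-5-methoxybenzaldehyde | COc1ccc(O)c(C=O)c1 | starting material
2 | 2-(hydroxymethyl)-4-methoxyphenol | COc1ccc(O)c(CO)c1 | intermediate
3 | 2-(hydroxymethyl)-4,4-dimethoxycyclohexa-2,5-dien-1-one | COC1(OC)C=CC(=O)C(CO)=C1 | intermediate
4 | (5R,6S)-5,6-epoxy-2-(hydroxymethyl)-4,4-dimethoxycyclohex-2-en-1-one | OCC1=CC(OC)(OC)[C@@H]2O[C@@H]2C1=O | intermediate
5 | (1S,5R,6R)-5,6-epoxy-2-(hydroxymethyl)-4,4-dimethoxycyclohex-2-en-1-ol, 1-OH trans to the epoxide | OCC1=CC(OC)(OC)[C@@H]2O[C@@H]2[C@H]1O | intermediate
6 | (4S,5R,6R)-5,6-epoxy-4-hydroxy-3-(hydroxymethyl)cyclohex-2-en-1-one | OCC1=CC(=O)[C@@H]2O[C@@H]2[C@H]1O | intermediate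
7 | (4S,5R,6R)-5,6-epoxy-4-hydroxy-3-(hydroxymethyl)-2-iodocyclohex-2-en-1-one | OCC1=C(I)C(=O)[C@@H]2O[C@@H]2[C@H]1O | intermediate
8 | (E)-tributyl(prop-1-en-1-yl)stannane | C/C=C/[Sn](CCCC)(CCCC)CCCC | starting material
9 | (4S,5R,6R)-5,6-epoxy-4-hydroxy-3-(hydroxymethyl)-2-[(E)-prop-1-en-1-yl]cyclohex-2-en-1-one | OCC1=C(/C=C/C)C(=O)[C@@H]2O[C@@H]2[C@H]1O | intermediate
10 | (4R,5R,6S)-4,5-epoxy-6-hydroxy-3-oxo-2-[(E)-prop-1-en-1-yl]cyclohex-1-ene-1-carbaldehyde | O=CC1=C(/C=C/C)C(=O)[C@@H]2O[C@@H]2[C@H]1O | intermediate (not isolated)
11 | (3R,6R,7R,8S)-6,7-epoxy-8-hydroxy-3-methyl-7,8-dihydro-3H-isochromen-5(6H)-one, methyl cis to the epoxide, OH trans to it | C[C@H]1OC=C2[C@H](O)[C@H]3O[C@H]3C(=O)C2=C1 | intermediate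
12 | 8-O-triethylsilyl ether of 11 | C[C@H]1OC=C2[C@H](O[Si](CC)(CC)CC)[C@H]3O[C@H]3C(=O)C2=C1 | intermediate (not isolated)
13 | 6-O-triethylsilyl ether of dienal 10 | O=CC1=C(/C=C/C)C(=O)[C@@H]2O[C@@H]2[C@H]1O[Si](CC)(CC)CC | intermediate (not isolated)
14 | (2Z,3Z)-5,6-epoxy-2-(prop-2-en-1-ylidene)-4-(triethylsilyloxy)-3-[(triethylsilyloxy)methylidene]cyclohexan-1-one, ring configuration as in 9 | C=C/C=C1\C(=O)[C@@H]2O[C@@H]2[C@@H](O[Si](CC)(CC)CC)/C1=C\O[Si](CC)(CC)CC | intermediate
15 | Diels–Alder adduct: new cyclohexene from CH(OTES)–C=C–CH(vinyl) of 14 and the enone C=C of 11; the former pyran ring-fusion carbon next to the ketone is quaternary and bonded to the CH–OTES carbon; pyran enol ether and free 8-OH retained; bis-TES ether | CC[Si](CC)(CC)O[C@H]1C2=C(C(=O)[C@@H]3O[C@@H]3[C@H]2O[Si](CC)(CC)CC)[C@@H](C=C)[C@@H]4[C@@H](C)OC=C5[C@H](O)[C@H]6O[C@H]6C(=O)[C@@]145 | intermediate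
16 | fully desilylated aldol (triol) of 15 | O[C@H]1C2=C(C(=O)[C@@H]3O[C@@H]3[C@H]2O)[C@@H](C=C)[C@@H]4[C@@H](C)OC=C5[C@H](O)[C@H]6O[C@H]6C(=O)[C@@]145 | intermediate (not isolated)
17 | seco keto-aldehyde: epoxyquinol enal and 5,6-dihydro-2H-pyran-fused epoxyquinol enone joined by the CH(vinyl)–CH bond | O=CC3=C(C(=O)[C@@H]4O[C@@H]4[C@H]3O)[C@@H](C=C)[C@H]1C3=C([C@H](O)[C@H]4O[C@H]4C3=O)CO[C@@H]1C | intermediate
18 | bis-O-TES ether of 17 with the enone as its triethylsilyl dienol ether (2H-pyran form), aldehyde free | O=CC3=C(C(=O)[C@@H]4O[C@@H]4[C@H]3O[Si](CC)(CC)CC)[C@@H](C=C)[C@H]1C2=C(O[Si](CC)(CC)CC)[C@@H]5O[C@@H]5[C@@H](O[Si](CC)(CC)CC)C2=CO[C@@H]1C | intermediate (not isolated)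
19 | tris-TES ether of 20: cycloocta-1,5-diene closed, CH–OTES cis to the CH–vinyl across the ring C=C | CC[Si](CC)(CC)O[C@H]2C3=C(C(=O)[C@@H]4O[C@@H]4[C@H]3O[Si](CC)(CC)CC)[C@@H](C=C)[C@H]1C3=C([C@H](O[Si](CC)(CC)CC)[C@H]4O[C@H]4C3=O)[C@@H]2O[C@@H]1C | intermediate
20 | vinyl triol: epoxytwinol A with one CH(CH3)–O bond opened to CH=CH2 and OH | O[C@H]2C3=C(C(=O)[C@@H]4O[C@@H]4[C@H]3O)[C@@H](C=C)[C@H]1C3=C([C@H](O)[C@H]4O[C@H]4C3=O)[C@@H]2O[C@@H]1C | intermediate
21 | epoxytwinol A | C[C@H]1O[C@H]2C3=C(C(=O)[C@@H]4O[C@@H]4[C@H]3O)[C@@H]1[C@H]1C3=C([C@H](O)[C@H]4O[C@H]4C3=O)[C@@H]2O[C@@H]1C | target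

**Step count.** Total: 14 steps. Longest linear sequence: 14 steps (1 → 21; compound 11 enters in both step 9 and step 10).

**Steps most likely to fail**

1. Step 12. The ring closure may go through the fully substituted α-carbon of the dienol ether and re-form the six-membered ring, or the silylated enal may be deprotonated at its doubly allylic C–H. The fallback sets out from 15 and avoids the open enal. The free hydroxyl of 15 is silylated with TESOTf and 2,6-lutidine to give the tris-silyl Diels–Alder adduct F1. F1 is then equilibrated with catalytic TESOTf (CH2Cl2, −40 → 0 °C): reversible retro-Mukaiyama-aldol ionisation to the silyl oxocarbenium and silyl dienol ether pair, followed by re-closure, lets the mixture drain to the conjugated γ-adduct. This 1,3-shift comes back to the route at 19.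

2. Step 10. Self-dimerisation of 11 may outrun the cross-cycloaddition, or the dienophile may add to the diene face syn to the silyloxy group. The fallback replaces the pericyclic union by a polar one and makes no new compound (F0). It sets out from 11 and 14. Compound 11 is silylated (TESCl, imidazole) to 12, which is isolated here because the silyl ether should no longer dimerise. Then 12 and 14 are combined with catalytic TESOTf and 2,6-di-tert-butyl-4-methylpyridine at −78 °C. Vinylogous Mukaiyama–Michael addition gives the silyl dienol ether 18 in the flask, which closes by the vinylogous Mukaiyama aldol of step 12. The fallback comes back to the route at 19.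

3. Step 9. Interception of the minor dienal tautomer may be inefficient, enolisation toward the carbinol carbon may lead to epoxide opening and aromatisation, or the vinyl group may end up inside the diene. The fallback sets out from 7 and builds the triene from a skipped precursor. Stille coupling of 7 with allyltributylstannane gives the allyl enone diol F2. MnO2 oxidation gives the allyl enal F3, which cannot electrocyclise. Its doubly allylic CH2 is then enolised by TESOTf and Et3N, with silylation of the hydroxyl, and the fallback comes back to the route at 14.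

**Further compounds**

F1 | step 12 | tris-TES ether of Diels–Alder adduct 15 | CC[Si](CC)(CC)O[C@H]1C2=C(C(=O)[C@@H]3O[C@@H]3[C@H]2O[Si](CC)(CC)CC)[C@@H](C=C)[C@@H]4[C@@H](C)OC=C5[C@H](O[Si](CC)(CC)CC)[C@H]6O[C@H]6C(=O)[C@@]145
F0 | step 10 | none | none
F2 | step 9 | (4S,5R,6R)-5,6-epoxy-4-hydroxy-3-(hydroxymethyl)-2-(prop-2-en-1-yl)cyclohex-2-en-1-one | OCC1=C(CC=C)C(=O)[C@@H]2O[C@@H]2[C@H]1O
F3 | step 9 | (4R,5R,6S)-4,5-epoxy-6-hydroxy-3-oxo-2-(prop-2-en-1-yl)cyclohex-1-ene-1-carbaldehyde | O=CC1=C(CC=C)C(=O)[C@@H]2O[C@@H]2[C@H]1O
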